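The pitfall with a curve that flattens is to take the charge for the end point. By the charge, X is the limiting reagent in Thursday's flask, yet at the last reading 31.8 % of its X has become G.

| setting | Thursday's | Sunday's | Saturday's | Tuesday's |
|---|---|---|---|---|
| X | 200 mM | 120 mM | 200 mM | 100 mM |
| Z | 400 mM | 320 mM | 200 mM | 400 mM |
| J | 6.00 mM | 6.00 mM | 6.00 mM | 2.00 mM |
| time |  |  |  | 9.4 min |

| Thursday's run: time / min | Thursday's run: [G] / mM | Sunday's run: time / min | Sunday's run: [G] / mM | Saturday's run: time / min | Saturday's run: [G] / mM |
|---|---|---|---|---|---|
| 0.42 | 7.4 | 0.42 | 12.4 | 0.42 | 3.7 |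
| 1.3 | 24.9 | 1.3 | 25.6 | 1.3 | 12.6 |
| 2.4 | 38.8 | 2.4 | 42.7 | 2.4 | 16.1 |
| 3.8 | 53.4 | 3.8 | 51.8 | 3.8 | 25.3 |
| 5.5 | 59.7 | 5.5 | 58.5 | 5.5 | 24.2 |
| 7.3 | 61.9 | 7.3 | 70.5 | 7.3 | 28.2 |
| 9.4 | 63.6 | 9.4 | 65.4 | 9.4 | 34.0 |

(scatter of a reading: 2 mM)

* how the opening rate goes with [X] round the charge of the Thursday's run: the exponent of the rate at two percent of X gone to G (one fixed amount of G, the same in the runs compared)
* how the opening rate goes with [Z] round the charge of the Thursday's run: the exponent of the rate at two percent of X gone to G
* G in the Tuesday's run at 9.4 min, as a share of the X charged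

- Overall: X + Z -> G, with J as catalyst.
- Constant volume, constant temperature.
- The analysis sees a species whether free or bound.
- An order is taken over about fifteen percent of the charge, up and down.

Here is what looks wrong. Sunday's flask holds less X (120 mM) and less Z (320 mM) than Thursday's, yet at its last reading it has turned 54.5 % of its X, a larger share.

I clear this up by following the flask rather than the charge. Over the first 1.3 min, Thursday's flask makes G at 19.2 mM min⁻¹. Dividing its last reading by that rate gives 3.32 min, the working life: the time the opening rate takes to make what the last reading shows. I picture a fork at each moment: whatever carries the reaction either makes G or is lost, at a chance of about 0.301 min⁻¹. These readings of G do not name what is lost. Sunday's flask gives a working life of 3.32 min, close to Thursday's. Its opening rate is also close to Thursday's, so its last reading is a similar G, and that G is a larger share of a smaller charge.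

The early readings give me 0.983 as the order in Z and −0.484 as the order in X. Thursday's, Sunday's and Saturday's flasks each hold 6.00 mM of J, and I assume first order in it. Tuesday's flask should then open at 8.93 mM min⁻¹ and, with Thursday's working life, reach 29.6 % of its X. The forecast is close to mine at 29 %, with −0.45 for X and 1 for Z. Its reading of the stall is “This looks like the catalyst dying with time”.

Tuesday's flask gives 32.5 % at 9.4 min. Round Thursday's charge the orders are −0.72 in X, steeper than forecast, and 1.1 in Z. The apparent order in J, early in Thursday's flask, is 1.1.

    J + X ⇌ JX, settled at all times (42.80 M⁻¹)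
    JX + Z → G + J (33.96 M⁻¹ min⁻¹)
    JX + X ⇌ JX2, settled at all times (12.80 M⁻¹)
    Z → Ez (0.3162 min⁻¹)

Saturday's flask has a rate of 10 mM min⁻¹ at two percent of Thursday's X turned. Multiplied by Thursday's working life, this gives 16.8 % of Saturday's X, and its last reading stands at 17.0 %.

All runs are calculated with made-up constants; noise was put on by code.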